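**Retrosynthetic overview**
The route rests on ring A, the 2,4-dioxygenated 6-propylbenzoyl ring: its six carbons and its ester carbonyl are a folded 3,5,7-trioxodecanoyl chain, and the acyl end of that chain is the depside ester to the C4 oxygen of ring B (the 2-methoxy-6-pentylbenzoic acid ring).
Disconnections, backwards: the benzyl ester of the ring B acid; the three O-methyl bonds; then, in one operation, the C1–C6 bond of ring A (aldol) and the ester C(=O)–O bond to C4 of ring B (ketene capture), leading to a diketo-dioxinone and benzyl olivetolate.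
The diketo-dioxinone comes from 2,2,6-trimethyl-1,3-dioxin-4-one by two C-acylations (acetyl chloride, then the Weinreb amide of butanoic acid); benzyl olivetolate comes from olivetol by formylation, oxidation and benzylation.
Ring order: ring B is bought as olivetol; ring A is the only ring built, and it is built on the preformed ester.
Key step: step 7

Remark: the target has no stereocentre; the tricarbonyl compounds are drawn as keto tautomers although they are largely enolised, and the transient cyclic aldol 17 should form as a stereoisomer mixture that is erased on aromatisation.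

**Route**

Step 1
Reactants: 1 2,2,6-trimethyl-4H-1,3-dioxin-4-one; 2 acetyl chloride
Product: 4 2,2-dimethyl-6-(2-oxopropyl)-4H-1,3-dioxin-4-one, via lithium dienolate 3 (not isolated)
Conditions: 1 (2 equiv), LiN(SiMe3)2 (2 equiv), THF, −78 °C; then 2 (1 equiv), −78 °C; 1 M HCl quench
Reagents that add atoms: none
Why: Gamma-deprotonation of the vinylogous ester gives dienolate 3, which undergoes Claisen-type C-acylation at the exocyclic carbon; the second equivalent of dienolate takes the proton of the more acidic beta-keto product, so the reaction should stop at mono-acylation.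

Step 2
Reactants: 5 butanoyl chloride
Product: 6 N-methoxy-N-methylbutanamide
Conditions: MeNHOMe·HCl, Et3N (2.2 equiv), CH2Cl2, 0 °C → rt
Reagents that add atoms: N,O-dimethylhydroxylamine hydrochloride, CNOC.Cl
Why: Nucleophilic acyl substitution of the acid chloride by the hydroxylamine (Weinreb amide formation), with Et3N taking up both equivalents of HCl.

Step 3
Reactants: 4 2,2-dimethyl-6-(2-oxopropyl)-4H-1,3-dioxin-4-one; 6 N-methoxy-N-methylbutanamide
Product: 9 6-(2,4-dioxoheptyl)-2,2-dimethyl-4H-1,3-dioxin-4-one, via dilithium dianion 7 (not isolated), via lithiated Weinreb adduct 8 (not isolated)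
Conditions: LiN(iPr)2 (2.2 equiv), THF, −78 → −40 °C; then 6, −78 → −20 °C; 1 M HCl to pH 3, cold
Reagents that add atoms: none
Why: Double deprotonation gives dianion 7, whose terminal and more reactive carbanion adds to the Weinreb amide (crossed Claisen acylation); adduct 8 should not collapse before the acid quench, which prevents over-addition and proton transfer from the 1,3-diketone product.

Step 4
Reactants: 10 olivetol (5-pentylbenzene-1,3-diol)
Product: 12 2,4-dihydroxy-6-pentylbenzaldehyde, via aryl iminium chloride 11 (not isolated)
Conditions: POCl3 (1.1 equiv), DMF, 0 °C → rt; then ice-water, 50 °C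
Reagents that add atoms: N,N-dimethylformamide, CN(C)C=O; water, O
Why: Vilsmeier–Haack formylation should attack the position ortho to one hydroxyl and para to the other (C4 of olivetol, next to the pentyl chain) rather than the crowded position between both hydroxyls, and hydrolysis of iminium 11 releases the aldehyde.

Step 5
Reactants: 12 2,4-dihydroxy-6-pentylbenzaldehyde
Product: 13 2,4-dihydroxy-6-pentylbenzoic acid (olivetolic acid)
Conditions: NaClO2, NaH2PO4, DMSO/H2O, 0 °C → rt
Reagents that add atoms: sodium chlorite, [Na+].[O-]Cl=O
Why: Pinnick (Lindgren) oxidation of the aldehyde under buffered conditions, with DMSO scavenging HOCl so that the electron-rich ring is not chlorinated; the acid is kept at or below room temperature because beta-resorcylic acids decarboxylate on heating.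

Step 6
Reactants: 13 2,4-dihydroxy-6-pentylbenzoic acid
Product: 14 benzyl 2,4-dihydroxy-6-pentylbenzoate (benzyl olivetolate)
Conditions: BnBr (1.05 equiv), KHCO3, DMF, rt
Reagents that add atoms: benzyl bromide, BrCc1ccccc1
Why: Bicarbonate deprotonates only the carboxylic acid, so SN2 O-alkylation of the carboxylate gives the benzyl ester and leaves both phenols free.

Step 7
Reactants: 9 6-(2,4-dioxoheptyl)-2,2-dimethyl-4H-1,3-dioxin-4-one; 14 benzyl 2,4-dihydroxy-6-pentylbenzoate
Product: 18 benzyl 4-[(2,4-dihydroxy-6-propylbenzoyl)oxy]-2-hydroxy-6-pentylbenzoate, via acylketene 15 (not isolated), via aryl trioxodecanoate 16 (not isolated), via cyclic aldol 17 (not isolated)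
Conditions: 9 (1 equiv), 14 (1.2 equiv), PhMe, 110 °C, acetone distilled off; cool to rt, Et3N, CH2Cl2; then HCl (4 M in 1,4-dioxane), rt
Reagents that add atoms: none
Why: Retro-hetero-Diels–Alder loss of acetone from 9 gives acylketene 15, the free C4 phenol of 14 adds across its C=C=O unit to give ester 16, Et3N enolises the C2 methylene (between ester and ketone) so that it attacks the C7 propyl ketone to give aldol 17, and HCl dehydrates and enolises 17 to the resorcylate ring A. The closest known reactions are the formation of aryl acetoacetates from 2,2,6-trimethyl-1,3-dioxin-4-one and phenols, and the alcohol trapping and base/acid or amine-mediated cycloaromatisation of diketo-dioxinones to resorcylates. Ring A closes by a 6-(enolexo)-exo-trig aldol between C2 and C7 of the chain (C1 and C6 of the new ring), a favoured mode. No stereocentre has to be controlled, since the two of 17 disappear on aromatisation. The step needs O-acylation at the C4 phenol only, which the hydrogen bond from the C2 phenol to the benzyl ester carbonyl should secure by making that hydroxyl less nucleophilic and more shielded; it also needs the C2-to-C7 aldol to beat O-cyclisation to a 4-hydroxy-2-pyrone and C6-to-C1 Claisen closure (both would expel the phenol), which a short thermolysis, a non-chelating amine base at room temperature and an alcohol-free medium are expected to favour. A further benefit is steric: the hindered depside linkage is already in place when C2 and C6 of ring A acquire their substituents, so no hindered benzoic acid has to be activated.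

Step 8
Reactants: 18 benzyl 4-[(2,4-dihydroxy-6-propylbenzoyl)oxy]-2-hydroxy-6-pentylbenzoate
Product: 19 benzyl 4-[(2,4-dimethoxy-6-propylbenzoyl)oxy]-2-methoxy-6-pentylbenzoate
Conditions: MeI (excess), K2CO3, acetone, reflux
Reagents that add atoms: iodomethane, CI
Why: Williamson O-methylation of the three phenoxides; the two hydrogen-bonded C2 hydroxyls should react more slowly than the ring A C4 hydroxyl but be alkylated on prolonged heating, while the hindered depside ester and the benzyl ester should survive the alcohol-free medium.

Step 9
Reactants: 19 benzyl 4-[(2,4-dimethoxy-6-propylbenzoyl)oxy]-2-methoxy-6-pentylbenzoate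
Product: 20 4-[(2,4-dimethoxy-6-propylbenzoyl)oxy]-2-methoxy-6-pentylbenzoic acid (target)
Conditions: H2 (1 atm), 10% Pd/C, EtOAc, rt
Reagents that add atoms: none
Why: Catalytic hydrogenolysis cleaves only the benzylic C–O bond of the benzyl ester; the aryl ester, the aryl methyl ethers and the arene rings are inert under these conditions.

**Compound list**
1 | 2,2,6-trimethyl-4H-1,3-dioxin-4-one | CC1=CC(=O)OC(C)(C)O1 | starting material
2 | acetyl chloride | CC(=O)Cl | starting material
3 | lithium dienolate of 1 (lithium 2,2-dimethyl-6-methylidene-6H-1,3-dioxin-4-olate) | [Li]OC1=CC(=C)OC(C)(C)O1 | intermediate (not isolated)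
4 | 2,2-dimethyl-6-(2-oxopropyl)-4H-1,3-dioxin-4-one | CC(=O)CC1=CC(=O)OC(C)(C)O1 | intermediate
5 | butanoyl chloride | CCCC(=O)Cl | starting material
6 | N-methoxy-N-methylbutanamide | CCCC(=O)N(C)OC | intermediate
7 | dilithium dianion of 4 (bis-enolate) | C=C(O[Li])C=C1C=C(O[Li])OC(C)(C)O1 | intermediate (not isolated)
8 | lithiated Weinreb adduct (dilithium alkoxide-enolate of the tetrahedral adduct of 7 and 6) | CCCC(O[Li])(N(C)OC)CC(O[Li])=CC1=CC(=O)OC(C)(C)O1 | intermediate (not isolated)
9 | 6-(2,4-dioxoheptyl)-2,2-dimethyl-4H-1,3-dioxin-4-one | CCCC(=O)CC(=O)CC1=CC(=O)OC(C)(C)O1 | intermediate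
10 | olivetol (5-pentylbenzene-1,3-diol) | CCCCCc1cc(O)cc(O)c1 | starting material
11 | [(2,4-dihydroxy-6-pentylphenyl)methylidene]dimethyliminium chloride | CCCCCc1cc(O)cc(O)c1C=[N+](C)C.[Cl-] | intermediate (not isolated)
12 | 2,4-dihydroxy-6-pentylbenzaldehyde | CCCCCc1cc(O)cc(O)c1C=O | intermediate
13 | 2,4-dihydroxy-6-pentylbenzoic acid (olivetolic acid) | CCCCCc1cc(O)cc(O)c1C(=O)O | intermediate
14 | benzyl 2,4-dihydroxy-6-pentylbenzoate | CCCCCc1cc(O)cc(O)c1C(=O)OCc1ccccc1 | intermediate
15 | 3,5,7-trioxodec-1-en-1-one (acylketene) | CCCC(=O)CC(=O)CC(=O)C=C=O | intermediate (not isolated)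
16 | benzyl 2-hydroxy-6-pentyl-4-[(3,5,7-trioxodecanoyl)oxy]benzoate | CCCC(=O)CC(=O)CC(=O)CC(=O)Oc1cc(O)c(C(=O)OCc2ccccc2)c(CCCCC)c1 | intermediate (not isolated)
17 | benzyl 2-hydroxy-4-[(2-hydroxy-4,6-dioxo-2-propylcyclohexane-1-carbonyl)oxy]-6-pentylbenzoate (stereoisomer mixture) | CCCC1(O)CC(=O)CC(=O)C1C(=O)Oc1cc(O)c(C(=O)OCc2ccccc2)c(CCCCC)c1 | intermediate (not isolated)
18 | benzyl 4-[(2,4-dihydroxy-6-propylbenzoyl)oxy]-2-hydroxy-6-pentylbenzoate | CCCCCc1cc(OC(=O)c2c(CCC)cc(O)cc2O)cc(O)c1C(=O)OCc1ccccc1 | intermediate
19 | benzyl 4-[(2,4-dimethoxy-6-propylbenzoyl)oxy]-2-methoxy-6-pentylbenzoate | CCCCCc1cc(OC(=O)c2c(CCC)cc(OC)cc2OC)cc(OC)c1C(=O)OCc1ccccc1 | intermediate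
20 | 4-[(2,4-dimethoxy-6-propylbenzoyl)oxy]-2-methoxy-6-pentylbenzoic acid | CCCCCc1cc(OC(=O)c2c(CCC)cc(OC)cc2OC)cc(OC)c1C(=O)O | target

**Summary**
Total step count: 9. Longest linear sequence: 6 steps (olivetol 10 through steps 4, 5, 6, 7, 8 and 9).

**Steps most likely to fail**

Step 7. Phenol addition to ketene 15 may be slower than for an aliphatic alcohol, so intramolecular O-cyclisation of 15, or of the activated aryl ester 16 under base, to a 4-hydroxy-2-pyrone with loss of the phenol may compete; reversion of 16 to the ketene by E1cB elimination would have the same effect. Fallback: the fallback sets out from 9 and uses the alcohol version of the capture followed by a classical depside esterification. Thermolysis of 9 in toluene with benzyl alcohol should give benzyl 3,5,7-trioxodecanoate F1, which K2CO3 in iPrOH/CH2Cl2 should cyclise to benzyl 2-hydroxy-4,6-dioxo-2-propylcyclohexane-1-carboxylate F2 and HCl should aromatise to benzyl 2,4-dihydroxy-6-propylbenzoate F3. MeI/K2CO3 would give benzyl 2,4-dimethoxy-6-propylbenzoate F4, and hydrogenolysis (H2, 10% Pd/C) would give 2,4-dimethoxy-6-propylbenzoic acid F5. Activation of F5 with (CF3CO)2O in toluene (mixed anhydride/acylium, which tolerates the 2,6-disubstituted acid) and reaction with the unchelated C4 phenol of 14 would give benzyl 4-[(2,4-dimethoxy-6-propylbenzoyl)oxy]-2-hydroxy-6-pentylbenzoate F6. One O-methylation (MeI, K2CO3) then returns to the route at 19.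

Step 8. The two hydrogen-bonded phenols may be alkylated incompletely, and forcing the reaction may lead to carbonate-induced cleavage or acyl transfer at the depside ester. Fallback: the fallback sets out from 18 and replaces phenoxide alkylation by redox condensation. Mitsunobu methylation (MeOH, PPh3, DIAD, THF, rt → 50 °C) generates no carbonate or free hydroxide and should convert 18 directly into 19, where it rejoins the route; no new compound is made on the way (F0).

Step 3. Dianion formation may be incomplete, proton transfer between the dianion and the amide or product may intervene, and the acid-sensitive diketo-dioxinone may be lost during the quench. Fallback: the fallback sets out from 4 and builds the same carbon–carbon bond by aldol addition and oxidation. Dianion 7 (LiN(iPr)2, THF, −78 °C) is added to butanal, an electrophile that cannot be deprotonated by its own adduct, to give racemic 6-(4-hydroxy-2-oxoheptyl)-2,2-dimethyl-4H-1,3-dioxin-4-one F7. Dess–Martin periodinane in CH2Cl2 at rt should oxidise F7 to the 1,3-diketone, rejoining the route at 9.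

**Further compounds**
F1 | step 7 | benzyl 3,5,7-trioxodecanoate | CCCC(=O)CC(=O)CC(=O)CC(=O)OCc1ccccc1
F2 | step 7 | benzyl 2-hydroxy-4,6-dioxo-2-propylcyclohexane-1-carboxylate (stereoisomer mixture) | CCCC1(O)CC(=O)CC(=O)C1C(=O)OCc1ccccc1
F3 | step 7 | benzyl 2,4-dihydroxy-6-propylbenzoate | CCCc1cc(O)cc(O)c1C(=O)OCc1ccccc1
F4 | step 7 | benzyl 2,4-dimethoxy-6-propylbenzoate | CCCc1cc(OC)cc(OC)c1C(=O)OCc1ccccc1
F5 | step 7 | 2,4-dimethoxy-6-propylbenzoic acid | CCCc1cc(OC)cc(OC)c1C(=O)O
F6 | step 7 | benzyl 4-[(2,4-dimethoxy-6-propylbenzoyl)oxy]-2-hydroxy-6-pentylbenzoate | CCCCCc1cc(OC(=O)c2c(CCC)cc(OC)cc2OC)cc(O)c1C(=O)OCc1ccccc1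
F0 | step 8 | none | none
F7 | step 3 | 6-(4-hydroxy-2-oxoheptyl)-2,2-dimethyl-4H-1,3-dioxin-4-one (racemic) | CCCC(O)CC(=O)CC1=CC(=O)OC(C)(C)O1
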